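in all of them: partner 50.4 mM; free catalyst 0.16 mM

| run | starting material | temperature | remark | time |
|---|---|---|---|---|
| alpha | 14 mM | 0 °C | run made earlier |  |
| south-east | 28 mM | 0 °C |  | 4.0 d |
| east | 28 mM |  | at −15 °C until 50 h, from then on at 15 °C | 4.0 d |
| north | 28 mM | −15 °C |  | 4.0 d |
| south | 28 mM | 15 °C |  | 4.0 d |

- alpha (time / h: target / %, starting material / %): 0.833: 7, 90; 2.00: 18, 82; 4.00: 38, 61; 10.0: 72, 25

(scatter of a reading: 2 percentage points)

- the earlier runs do not show what temperature does; that part of a forecast is a guess
- a reading or a percentage of target counts all its forms, free or not

- the best flask by amount of target, in percent of the starting material charged; "all alike" if 1.5 percentage points covers them all (south-east / east / north / south / all alike)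
- amount of target at the end, in percent of the starting material charged, south-east
- amount of target at the end, in percent of the starting material charged, east
- amount of target at the end, in percent of the starting material charged, north
- amount of target at the end, in percent of the starting material charged, south

The easy step came first: I turned the alpha target readings into concentration. By 4.00 h alpha had made 5.32 mM, a mean rate of 1.33 mM h⁻¹. Between 2.00 h and 4.00 h the slope read 1.40 mM h⁻¹, a little higher than that mean, although starting material had fallen to 61%. Given the scatter of 2 percentage points, I took the rate as steady down to about 8.54 mM of starting material; after that the slope read 0.793 mM h⁻¹, lower.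

So I carried one quantity, the clearing time: the smaller charge divided by the steady rate. For south-east, with the same partner and free catalyst as alpha, I reckoned 21.1 h, far shorter than the 4.0 d allowed. My curve of target left the origin at 1.33 mM h⁻¹ and ran straight to a knee at 14.6 h, with 69.5% of the charge converted. It then bent as alpha had, with 3.50 mM of starting material still there near 20.6 h, so the clearing time marked the end of the straight line, and my curve's tail ran on past it. With partner at 1.80 equivalents, taken one for one, target ran into a level near the balance read at alpha's last point, 97.0%. The runs do not show what temperature does, so I reckoned no further for the other flasks.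

The forecast differed from me in shape, saying that starting material “falls roughly first order”. It gave 96% for south-east, 95% for east, 87% for north and 93% for south, with south-east best.

The flasks gave 97.6% in south-east, 85.8% in east, 65.5% in north and 72.6% in south, with south-east best. The forecast held for south-east but stood above the flask in east, north and south.

    free catalyst + target ⇌ idle complex, settled at all times (K = 9.60 L mol⁻¹, ΔH = −23.0 kJ mol⁻¹)
    catalyst intermediate C → free catalyst + target (k = 0.200 min⁻¹, Ea = 86.0 kJ mol⁻¹)
    target → over-reaction product (k = 4.70 × 10⁻⁶ min⁻¹, Ea = 109 kJ mol⁻¹)
    starting material + catalyst intermediate B → catalyst intermediate C (k = 31.0 L mol⁻¹ min⁻¹, Ea = 37.0 kJ mol⁻¹)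
    catalyst intermediate A → catalyst intermediate B (k = 82.0 min⁻¹, Ea = 54.0 kJ mol⁻¹)
    partner + free catalyst → catalyst intermediate A (k = 840 L mol⁻¹ min⁻¹, Ea = 38.0 kJ mol⁻¹)
    (constants at 0 °C)

South-east had not come to rest at 4.0 d. Starting material was down to 0.00502% by 2.00 d, well past my clearing time of 21.1 h, and partner stood at 44.1% of its charge. Yet at 40.0 d target had slid from 97.6% to 76.5%, while over-reaction product rose from 2.38% to 23.5%. Taken as a first-order slide, that is 0.00677 d⁻¹, so I reckoned about 2.11% of target lost in the 3.12 d after my clearing time.

In a neighbour of south-east charged with 20 mM of partner, partner was the smaller charge, the limiting reagent; carrying the steady rate over unchanged, an assumption alpha does not test at this partner, I reckoned a clearing time of 15.0 h and a one-for-one level of 71.4%. That neighbour gave 69.7% of target, with 0% of partner and 29% of starting material left.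

The earlier runs and the new flask were generated by integration on assumed constants; noise was put on by code.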